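The route rests on cutting ring 1 (the styryl-bearing dihydrobenzofuran) at C2–aryl and C3–C3a. C2 (bonded to O1 and the 4-hydroxyphenyl group) and C3 (bonded to C3a and to C4′ of the central ring) are neighbouring benzylic CH carbons. An E-alkene between them, already attached to C4′ of ring 2, can therefore take up one aryl group on each carbon. One palladium-catalysed conjunctive coupling of the derived alkenylboron ate complex does this in anti fashion, sets both stereocentres and leaves boron on C2 as the future O1. The precursor is enantiopure trans ring 2 with an E-vinylboronic ester at C4′.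

Key step: step 13

Remark on the chemistry: unprimed locants refer to ring 1 and primed ones to ring 2; boron carries the mac diol (cis-1,2-dimethylacenaphthylene-1,2-diol) instead of pinacol, because β-substituted alkenyl pinacol boronates mainly undergo direct Suzuki coupling under conjunctive conditions; a nitrile is the SNAr-activating group, so that one reduction gives the aldehyde; the hand of Rh2(PTAD)4 and of the MandyPhos ligand is assumed to be the one that gives the configurations drawn, to be fixed on first runs.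

Step 1
Reactants: 1 1-bromo-3,5-dimethoxybenzene
Product: 2 2-bromo-4,6-dimethoxybenzaldehyde
Conditions: POCl3, DMF, 0 → 90 °C; aq. NaOAc
Reagents that add atoms: N,N-dimethylformamide CN(C)C=O; water O
Why: Vilsmeier–Haack formylation should go to the carbon ortho to bromine, which is para to one methoxy group and ortho to the other, and not to the more crowded carbon between the two methoxy groups.

Step 2
Reactants: 2 2-bromo-4,6-dimethoxybenzaldehyde
Product: 3 2-bromo-6-hydroxy-4-methoxybenzaldehyde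
Conditions: BCl3 (1.1 equiv), CH2Cl2, −78 → 0 °C
Reagents that add atoms: none
Why: BCl3 chelated between the aldehyde oxygen and the ortho methoxy oxygen should cleave only that ether (chelation-controlled mono-demethylation).

Step 3
Reactants: 3 2-bromo-6-hydroxy-4-methoxybenzaldehyde; 4 4-methoxybenzyl chloride
Product: 5 2-bromo-4-methoxy-6-[(4-methoxybenzyl)oxy]benzaldehyde
Conditions: K2CO3, DMF, 60 °C
Reagents that add atoms: none
Why: Williamson etherification of the phenoxide installs the benzylic CH2 that later becomes C2′ together with its 4-methoxyphenyl group.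

Step 4
Reactants: 5 2-bromo-4-methoxy-6-[(4-methoxybenzyl)oxy]benzaldehyde; 1 1-bromo-3,5-dimethoxybenzene
Product: 7 {2-bromo-4-methoxy-6-[(4-methoxybenzyl)oxy]phenyl}(3,5-dimethoxyphenyl)methanol (racemic), via 3,5-dimethoxyphenylmagnesium bromide 6 (not isolated)
Conditions: 1, Mg, THF, reflux; then 5, THF, 0 °C → rt; aq. NH4Cl
Reagents that add atoms: none
Why: Grignard addition to the aldehyde is faster than any exchange at the aryl bromide and gives the diarylmethanol, whose stereocentre is removed in the next step.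

Step 5
Reactants: 7 {2-bromo-4-methoxy-6-[(4-methoxybenzyl)oxy]phenyl}(3,5-dimethoxyphenyl)methanol
Product: 8 {2-bromo-4-methoxy-6-[(4-methoxybenzyl)oxy]phenyl}(3,5-dimethoxyphenyl)methanone
Conditions: Dess–Martin periodinane, NaHCO3, CH2Cl2, rt
Reagents that add atoms: none
Why: Dess–Martin oxidation converts a diarylmethanol into the benzophenone under neutral conditions that leave the 4-methoxybenzyl ether intact.

Step 6
Reactants: 8 {2-bromo-4-methoxy-6-[(4-methoxybenzyl)oxy]phenyl}(3,5-dimethoxyphenyl)methanone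
Product: 9 hydrazone of ketone 8 (E/Z mixture)
Conditions: N2H4·H2O (excess), AcOH (cat.), n-BuOH, 110 °C
Reagents that add atoms: hydrazine NN
Why: Acid-catalysed condensation with excess hydrazine at elevated temperature should overcome the hindrance of the doubly ortho-substituted ketone (hydrazone formation).

Step 7
Reactants: 9 hydrazone of ketone 8
Product: 11 (2R,3S)-4-bromo-3-(3,5-dimethoxyphenyl)-6-methoxy-2-(4-methoxyphenyl)-2,3-dihydro-1-benzofuran (cis), via diaryldiazomethane 10 (not isolated)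
Conditions: MnO2, CH2Cl2, 0 °C; filter; Rh2(S-PTAD)4 {dirhodium tetrakis[(S)-(1-adamantyl)(N-phthalimido)acetate]} (1 mol%), CH2Cl2, 0 °C → rt
Reagents that add atoms: none
Why: MnO2 dehydrogenates the hydrazone to 10, and the dirhodium carboxylate (divalent rhodium) turns it into a donor/donor carbene that inserts into the benzylic ether C–H bond five atoms away (enantioselective intramolecular C–H insertion), the chiral carboxylates fixing C3′ and giving the kinetic cis isomer.

Step 8
Reactants: 11 (2R,3S)-4-bromo-3-(3,5-dimethoxyphenyl)-6-methoxy-2-(4-methoxyphenyl)-2,3-dihydro-1-benzofuran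
Product: 12 (2S,3S)-4-bromo-3-(3,5-dimethoxyphenyl)-6-methoxy-2-(4-methoxyphenyl)-2,3-dihydro-1-benzofuran (trans)
Conditions: CF3CO2H, CH2Cl2, 0 °C → rt
Reagents that add atoms: none
Why: Acid reversibly ionises the C2′–O bond to a 4-methoxybenzylic cation and reclosure gives the more stable trans isomer, while C3′ takes no part and keeps its configuration (acid-mediated cis-to-trans epimerisation of a 2-aryl-2,3-dihydrobenzofuran).

Step 9
Reactants: 12 (2S,3S)-4-bromo-3-(3,5-dimethoxyphenyl)-6-methoxy-2-(4-methoxyphenyl)-2,3-dihydro-1-benzofuran; 13 (E)-2-(4,4,5,5-tetramethyl-1,3,2-dioxaborolan-2-yl)ethenylboronic acid MIDA ester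
Product: 14 MIDA boronate of (E)-2-[(2S,3S)-3-(3,5-dimethoxyphenyl)-6-methoxy-2-(4-methoxyphenyl)-2,3-dihydro-1-benzofuran-4-yl]ethenylboronic acid
Conditions: Pd(OAc)2 (5 mol%), SPhos (10 mol%), K3PO4 (anhydrous), THF/DMSO, 50 °C
Reagents that add atoms: none
Why: Suzuki–Miyaura coupling takes place only at the pinacol boronate, because the tetracoordinate MIDA boronate does not transmetalate without water, and the E geometry is retained.

Step 10
Reactants: 15 acenaphthoquinone (acenaphthylene-1,2-dione)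
Product: 16 cis-1,2-dimethyl-1,2-dihydroacenaphthylene-1,2-diol (mac diol, meso)
Conditions: AlMe3 (3 equiv), toluene, 0 °C → rt; aq. potassium sodium tartrate; recrystallisation
Reagents that add atoms: trimethylaluminium C[Al](C)C
Why: Double methyl addition to the 1,2-diketone should give the cis diol, the second methyl entering anti to the bulky aluminium alkoxide, and any trans isomer is removed by crystallisation.

Step 11
Reactants: 14 MIDA boronate of the E-alkenylboronic acid; 16 cis-1,2-dimethyl-1,2-dihydroacenaphthylene-1,2-diol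
Product: 18 mac ester (cyclic boronate of diol 16) of (E)-2-[(2S,3S)-3-(3,5-dimethoxyphenyl)-6-methoxy-2-(4-methoxyphenyl)-2,3-dihydro-1-benzofuran-4-yl]ethenylboronic acid, the E-alkenyl boronate on C4′ of trans ring 2, via alkenylboronic acid 17 (not isolated)
Conditions: 1 M aq. NaOH, THF, rt, 15 min; pH 7 phosphate buffer, extraction; then 16, MgSO4, CH2Cl2, rt
Reagents that add atoms: none
Why: Mild aqueous base hydrolyses the MIDA boronate, and condensation of the boronic acid with the cis diol (boronic ester formation) is driven by removal of water.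

Step 12
Reactants: 19 4-fluoro-3-hydroxybenzonitrile
Product: 20 5-cyano-2-fluorophenyl trifluoromethanesulfonate
Conditions: (CF3SO2)2O, pyridine, CH2Cl2, 0 °C
Reagents that add atoms: trifluoromethanesulfonic anhydride O=S(=O)(OS(=O)(=O)C(F)(F)F)C(F)(F)F
Why: O-Sulfonylation of the phenol gives an electron-poor aryl triflate whose fluorine is para to the nitrile.

Step 13
Reactants: 18 E-alkenyl mac boronate on C4′ of trans ring 2; 20 5-cyano-2-fluorophenyl trifluoromethanesulfonate; 21 4-bromoanisole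
Product: 24 mac ester of (1S,2S)-2-(5-cyano-2-fluorophenyl)-2-[(2S,3S)-3-(3,5-dimethoxyphenyl)-6-methoxy-2-(4-methoxyphenyl)-2,3-dihydro-1-benzofuran-4-yl]-1-(4-methoxyphenyl)ethylboronic acid (boron on the future C2, fluoro nitrile arene on the future C3), via 4-methoxyphenyllithium 22 (not isolated), via lithium alkenyl(aryl)borate complex 23 (not isolated)
Conditions: 21, t-BuLi (2 equiv), Et2O, −78 °C; add to 18, THF, −78 °C → rt; solvent exchange to THF; 20 (1.2 equiv), NaOTf (2 equiv), Pd(OAc)2 (3 mol%), MandyPhos ligand [1,1′-bis(diarylphosphino)-2,2′-bis(α-dimethylaminobenzyl)ferrocene, aryl = 4-methoxy-3,5-dimethylphenyl] (3.6 mol%), THF, 60 °C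
Reagents that add atoms: none
Why: 22 adds to the boron of 18 to give the four-coordinate borate 23; the arylpalladium triflate from oxidative addition of 20 to zerovalent palladium binds the alkene of 23 and triggers a 1,2-shift of the 4-methoxyphenyl group from boron to C2 anti to palladium, and reductive elimination from the benzylic alkylpalladium (divalent palladium) then forms C3–C3a. This is the palladium-catalysed enantioselective conjunctive cross-coupling of alkenylboron ate complexes with aryl triflates, extended here to a β-aryl alkenyl boronate and an ortho-fluorinated triflate. No ring is closed in this step. The relative configuration of C2 and C3 follows from the E alkene and the anti addition, which corresponds to the trans ring after stereoretentive oxidation and O-arylation; the absolute configuration is set by the chiral bisphosphine on palladium, with the ring 2 stereocentres as a secondary bias. The step needs the metalate shift to outrun direct alkenyl transfer to palladium (Suzuki coupling), which the mac diol on boron secures for β-substituted alkenyl boronates, and it needs halide-free cationic palladium, which the triflate and NaOTf as bromide scavenger secure. The nitrile survives because no free aryllithium is left once 23 has formed.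

Step 14
Reactants: 24 mac ester of the 1,2,2-triarylethylboronic acid
Product: 25 3-{(1S,2S)-1-[(2S,3S)-3-(3,5-dimethoxyphenyl)-6-methoxy-2-(4-methoxyphenyl)-2,3-dihydro-1-benzofuran-4-yl]-2-hydroxy-2-(4-methoxyphenyl)ethyl}-4-fluorobenzonitrile
Conditions: NaBO3·4H2O, THF/H2O, rt
Reagents that add atoms: sodium perborate [Na+].[Na+].O[B-]1(O)OO[B-](O)(O)OO1
Why: Peroxide attack on boron and 1,2-shift of carbon from boron to oxygen replace boron by hydroxyl with retention at C2 (boronate oxidation), and perborate at room temperature is mild enough to spare the nitrile.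

Step 15
Reactants: 25 fluoro nitrile alcohol
Product: 26 (2S,3S)-3-[(2S,3S)-3-(3,5-dimethoxyphenyl)-6-methoxy-2-(4-methoxyphenyl)-2,3-dihydro-1-benzofuran-4-yl]-2-(4-methoxyphenyl)-2,3-dihydro-1-benzofuran-5-carbonitrile (both rings trans)
Conditions: NaH, DMF, 0 °C → rt
Reagents that add atoms: none
Why: The alkoxide displaces the fluoride para to the nitrile through a five-membered transition state (intramolecular SNAr), which closes ring 1 without touching either stereocentre.

Step 16
Reactants: 26 bis(dihydrobenzofuran) nitrile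
Product: 27 (2S,3S)-3-[(2S,3S)-3-(3,5-dimethoxyphenyl)-6-methoxy-2-(4-methoxyphenyl)-2,3-dihydro-1-benzofuran-4-yl]-2-(4-methoxyphenyl)-2,3-dihydro-1-benzofuran-5-carbaldehyde
Conditions: i-Bu2AlH, CH2Cl2, −78 → −20 °C; aq. potassium sodium tartrate, then dilute aq. HCl
Reagents that add atoms: water O
Why: One hydride adds to the nitrile and stops at the N-aluminated stage, which aqueous acid hydrolyses to the aldehyde (partial reduction of a nitrile).

Step 17
Reactants: 27 bis(dihydrobenzofuran) aldehyde; 28 diethyl (3,5-dimethoxybenzyl)phosphonate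
Product: 29 heptamethyl ether of trans-diptoindonesin B, (2S,3S)-5-[(E)-2-(3,5-dimethoxyphenyl)ethenyl]-3-[(2S,3S)-3-(3,5-dimethoxyphenyl)-6-methoxy-2-(4-methoxyphenyl)-2,3-dihydro-1-benzofuran-4-yl]-2-(4-methoxyphenyl)-2,3-dihydro-1-benzofuran
Conditions: KOt-Bu, THF, 0 °C → rt
Reagents that add atoms: none
Why: Horner–Wadsworth–Emmons olefination with a benzylic phosphonate gives the E-stilbene by reversible addition and syn elimination of diethyl phosphate, and the benzylic stereocentres are not acidic enough to be disturbed.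

Step 18
Reactants: 29 heptamethyl ether of trans-diptoindonesin B
Product: 30 trans-diptoindonesin B
Conditions: BCl3, n-Bu4NI, CH2Cl2, −78 °C → rt; MeOH, aq. NaHCO3
Reagents that add atoms: none
Why: Boron coordinates each aryl methyl ether and iodide removes the methyl group by SN2 (Lewis acid-mediated ether cleavage), a mild variant that should spare the dihydrobenzofuran C–O bonds and the stilbene.

Compound list
1 | 1-bromo-3,5-dimethoxybenzene | COc1cc(Br)cc(OC)c1 | starting material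
2 | 2-bromo-4,6-dimethoxybenzaldehyde | COc1cc(Br)c(C=O)c(OC)c1 | intermediate
3 | 2-bromo-6-hydroxy-4-methoxybenzaldehyde | COc1cc(O)c(C=O)c(Br)c1 | intermediate
4 | 4-methoxybenzyl chloride | COc1ccc(CCl)cc1 | starting material
5 | 2-bromo-4-methoxy-6-[(4-methoxybenzyl)oxy]benzaldehyde | COc1ccc(COc2cc(OC)cc(Br)c2C=O)cc1 | intermediate
6 | 3,5-dimethoxyphenylmagnesium bromide | COc1cc(OC)cc([Mg]Br)c1 | intermediate
7 | {2-bromo-4-methoxy-6-[(4-methoxybenzyl)oxy]phenyl}(3,5-dimethoxyphenyl)methanol (racemic) | COc1ccc(COc2cc(OC)cc(Br)c2C(O)c2cc(OC)cc(OC)c2)cc1 | intermediate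
8 | {2-bromo-4-methoxy-6-[(4-methoxybenzyl)oxy]phenyl}(3,5-dimethoxyphenyl)methanone | COc1ccc(COc2cc(OC)cc(Br)c2C(=O)c2cc(OC)cc(OC)c2)cc1 | intermediate
9 | hydrazone of ketone 8 | COc1ccc(COc2cc(OC)cc(Br)c2C(=NN)c2cc(OC)cc(OC)c2)cc1 | intermediate
10 | {2-bromo-4-methoxy-6-[(4-methoxybenzyl)oxy]phenyl}(3,5-dimethoxyphenyl)diazomethane | COc1ccc(COc2cc(OC)cc(Br)c2C(=[N+]=[N-])c2cc(OC)cc(OC)c2)cc1 | intermediate
11 | (2R,3S)-4-bromo-3-(3,5-dimethoxyphenyl)-6-methoxy-2-(4-methoxyphenyl)-2,3-dihydro-1-benzofuran (cis) | Brc1cc(OC)cc2c1[C@H](c1cc(OC)cc(OC)c1)[C@H](c1ccc(OC)cc1)O2 | intermediate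
12 | (2S,3S)-4-bromo-3-(3,5-dimethoxyphenyl)-6-methoxy-2-(4-methoxyphenyl)-2,3-dihydro-1-benzofuran (trans ring 2) | Brc1cc(OC)cc2c1[C@H](c1cc(OC)cc(OC)c1)[C@@H](c1ccc(OC)cc1)O2 | intermediate
13 | (E)-2-(4,4,5,5-tetramethyl-1,3,2-dioxaborolan-2-yl)ethenylboronic acid MIDA ester | CN1CC(=O)OB(/C=C/B2OC(C)(C)C(C)(C)O2)OC(=O)C1 | starting material
14 | MIDA boronate of (E)-2-[(2S,3S)-3-(3,5-dimethoxyphenyl)-6-methoxy-2-(4-methoxyphenyl)-2,3-dihydro-1-benzofuran-4-yl]ethenylboronic acid | CN1CC(=O)OB(/C=C/c2cc(OC)cc3c2[C@H](c2cc(OC)cc(OC)c2)[C@@H](c2ccc(OC)cc2)O3)OC(=O)C1 | intermediate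
15 | acenaphthoquinone | O=C1C(=O)c2cccc3cccc1c23 | starting material
16 | cis-1,2-dimethyl-1,2-dihydroacenaphthylene-1,2-diol (mac diol) | C[C@]1(O)[C@@](C)(O)c2cccc3cccc1c23 | intermediate
17 | (E)-2-[(2S,3S)-3-(3,5-dimethoxyphenyl)-6-methoxy-2-(4-methoxyphenyl)-2,3-dihydro-1-benzofuran-4-yl]ethenylboronic acid | OB(O)/C=C/c1cc(OC)cc2c1[C@H](c1cc(OC)cc(OC)c1)[C@@H](c1ccc(OC)cc1)O2 | intermediate
18 | mac ester of boronic acid 17 (E-alkenyl boronate on C4′ of trans ring 2) | B1(/C=C/c2cc(OC)cc3c2[C@H](c2cc(OC)cc(OC)c2)[C@@H](c2ccc(OC)cc2)O3)O[C@@]2(C)c3cccc4cccc(c34)[C@@]2(C)O1 | intermediate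
19 | 4-fluoro-3-hydroxybenzonitrile | N#Cc1ccc(F)c(O)c1 | starting material
20 | 5-cyano-2-fluorophenyl trifluoromethanesulfonate | N#Cc1ccc(F)c(OS(=O)(=O)C(F)(F)F)c1 | intermediate
21 | 4-bromoanisole | COc1ccc(Br)cc1 | starting material
22 | 4-methoxyphenyllithium | [Li]c1ccc(OC)cc1 | intermediate
23 | lithium alkenyl(4-methoxyphenyl)borate of the mac diol (boron configuration undefined) | [Li+].COc1ccc(cc1)[B-]1(/C=C/c2cc(OC)cc3c2[C@H](c2cc(OC)cc(OC)c2)[C@@H](c2ccc(OC)cc2)O3)O[C@@]2(C)c3cccc4cccc(c34)[C@@]2(C)O1 | intermediate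
24 | mac ester of (1S,2S)-2-(5-cyano-2-fluorophenyl)-2-[(2S,3S)-3-(3,5-dimethoxyphenyl)-6-methoxy-2-(4-methoxyphenyl)-2,3-dihydro-1-benzofuran-4-yl]-1-(4-methoxyphenyl)ethylboronic acid | COc1ccc([C@H]([C@H](c2cc(C#N)ccc2F)c2cc(OC)cc3c2[C@H](c2cc(OC)cc(OC)c2)[C@@H](c2ccc(OC)cc2)O3)B2O[C@@]3(C)c4cccc5cccc(c45)[C@@]3(C)O2)cc1 | intermediate
25 | 3-{(1S,2S)-1-[(2S,3S)-3-(3,5-dimethoxyphenyl)-6-methoxy-2-(4-methoxyphenyl)-2,3-dihydro-1-benzofuran-4-yl]-2-hydroxy-2-(4-methoxyphenyl)ethyl}-4-fluorobenzonitrile | COc1ccc([C@H]([C@H](c2cc(C#N)ccc2F)c2cc(OC)cc3c2[C@H](c2cc(OC)cc(OC)c2)[C@@H](c2ccc(OC)cc2)O3)O)cc1 | intermediate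
26 | (2S,3S)-3-[(2S,3S)-3-(3,5-dimethoxyphenyl)-6-methoxy-2-(4-methoxyphenyl)-2,3-dihydro-1-benzofuran-4-yl]-2-(4-methoxyphenyl)-2,3-dihydro-1-benzofuran-5-carbonitrile | COc1ccc([C@H]2Oc3ccc(C#N)cc3[C@@H]2c2cc(OC)cc3c2[C@H](c2cc(OC)cc(OC)c2)[C@@H](c2ccc(OC)cc2)O3)cc1 | intermediate
27 | (2S,3S)-3-[(2S,3S)-3-(3,5-dimethoxyphenyl)-6-methoxy-2-(4-methoxyphenyl)-2,3-dihydro-1-benzofuran-4-yl]-2-(4-methoxyphenyl)-2,3-dihydro-1-benzofuran-5-carbaldehyde | COc1ccc([C@H]2Oc3ccc(C=O)cc3[C@@H]2c2cc(OC)cc3c2[C@H](c2cc(OC)cc(OC)c2)[C@@H](c2ccc(OC)cc2)O3)cc1 | intermediate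
28 | diethyl (3,5-dimethoxybenzyl)phosphonate | CCOP(=O)(Cc1cc(OC)cc(OC)c1)OCC | starting material
29 | heptamethyl ether of trans-diptoindonesin B | COc1ccc([C@H]2Oc3ccc(/C=C/c4cc(OC)cc(OC)c4)cc3[C@@H]2c2cc(OC)cc3c2[C@H](c2cc(OC)cc(OC)c2)[C@@H](c2ccc(OC)cc2)O3)cc1 | intermediate
30 | trans-diptoindonesin B | Oc1ccc([C@H]2Oc3ccc(/C=C/c4cc(O)cc(O)c4)cc3[C@@H]2c2cc(O)cc3c2[C@H](c2cc(O)cc(O)c2)[C@@H](c2ccc(O)cc2)O3)cc1 | target

Total step count: 18. Longest linear sequence: 16 (steps 1–9, 11, 13–18); steps 10 and 12 are side branches.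

Steps most likely to fail

Step 13. The borate may hand its alkenyl group directly to arylpalladium (Suzuki pathway), or palladium may bind the alkene face that the ring 2 stereocentres favour against the ligand. The fallback builds ring 1 by the carbene C–H insertion used for ring 2; it sets out from 12 and comes back at 29. 5-Bromo-2-[(4-methoxybenzyl)oxy]benzaldehyde F1 is made from 5-bromosalicylaldehyde and 4 (K2CO3, DMF). Bromine–lithium exchange on 12 (n-BuLi, THF, −78 °C) gives the aryllithium F2, which adds to F1 to give the diarylmethanol F3. Dess–Martin oxidation gives the ketone F4, hydrazine the hydrazone F5, and MnO2 the diazo compound F6, which is not isolated. Rh2(PTAD)4 then gives the cis-dihydrobenzofuran F7 by insertion into the 4-methoxybenzyl ether C–H bond, and CF3CO2H epimerises C2 to the trans bromide F8. A Heck reaction of F8 with 3,5-dimethoxystyrene (Pd(OAc)2, P(o-tol)3, NaOAc, DMF, 110 °C) gives 29.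

Step 7. Diazo formation at the doubly ortho-substituted ketone may be slow, and enantio- or diastereocontrol in the insertion may erode. The fallback is a racemic construction followed by resolution and also bypasses steps 6 and 8; it sets out from 8 and comes back at 12. Methylene transfer from trimethylsulfonium iodide and n-BuLi (THF, 0 °C) gives the 2,2-diaryloxirane F9. ZnI2 in benzene rearranges it (Meinwald rearrangement) to the diarylacetaldehyde F10, and 4-methoxyphenylmagnesium bromide adds to give the carbinol F11 as a diastereomer mixture. CF3CO2H with anisole in CH2Cl2 ionises the carbinol; the ether oxygen closes the ring and the 4-methoxybenzyl group is lost, which gives the racemic trans-dihydrobenzofuran F12 from both diastereomers. Preparative chromatography on a chiral stationary phase gives 12.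

Step 18. Seven-fold ether cleavage may stall, the benzylic C–O bonds may ionise, and the electron-rich stilbene may be protonated and react on. The fallback cleaves the ethers before the stilbene exists and ends with fluoride; it sets out from 26 and comes back at 30. BCl3 and n-Bu4NI on 26 give the pentaphenol nitrile F13, and t-BuMe2SiCl with imidazole (DMF) gives the penta-silyl ether F14. i-Bu2AlH reduces F14 to the aldehyde F15. Olefination of F15 with the known phosphonate diethyl [3,5-bis(tert-butyldimethylsilyloxy)benzyl]phosphonate F16 (NaH, THF) gives the hepta-silyl E-stilbene F17, and n-Bu4NF buffered with AcOH (THF, 0 °C) gives 30.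

Further compounds
F1 | step 13 | 5-bromo-2-[(4-methoxybenzyl)oxy]benzaldehyde | COc1ccc(COc2ccc(Br)cc2C=O)cc1
F2 | step 13 | [(2S,3S)-3-(3,5-dimethoxyphenyl)-6-methoxy-2-(4-methoxyphenyl)-2,3-dihydro-1-benzofuran-4-yl]lithium | [Li]c1cc(OC)cc2c1[C@H](c1cc(OC)cc(OC)c1)[C@@H](c1ccc(OC)cc1)O2
F3 | step 13 | {5-bromo-2-[(4-methoxybenzyl)oxy]phenyl}[ring 2 C4′-aryl]methanol (carbinol epimers) | OC(c1cc(Br)ccc1OCc1ccc(OC)cc1)c1cc(OC)cc2c1[C@H](c1cc(OC)cc(OC)c1)[C@@H](c1ccc(OC)cc1)O2
F4 | step 13 | {5-bromo-2-[(4-methoxybenzyl)oxy]phenyl}[ring 2 C4′-aryl]methanone | O=C(c1cc(Br)ccc1OCc1ccc(OC)cc1)c1cc(OC)cc2c1[C@H](c1cc(OC)cc(OC)c1)[C@@H](c1ccc(OC)cc1)O2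
F5 | step 13 | hydrazone of ketone F4 | NN=C(c1cc(Br)ccc1OCc1ccc(OC)cc1)c1cc(OC)cc2c1[C@H](c1cc(OC)cc(OC)c1)[C@@H](c1ccc(OC)cc1)O2
F6 | step 13 | diaryldiazomethane from F5 | [N-]=[N+]=C(c1cc(Br)ccc1OCc1ccc(OC)cc1)c1cc(OC)cc2c1[C@H](c1cc(OC)cc(OC)c1)[C@@H](c1ccc(OC)cc1)O2
F7 | step 13 | (2R,3S)-5-bromo-3-[ring 2 C4′-aryl]-2-(4-methoxyphenyl)-2,3-dihydro-1-benzofuran (cis ring 1) | COc1ccc([C@@H]2Oc3ccc(Br)cc3[C@@H]2c2cc(OC)cc3c2[C@H](c2cc(OC)cc(OC)c2)[C@@H](c2ccc(OC)cc2)O3)cc1
F8 | step 13 | (2S,3S)-5-bromo-3-[ring 2 C4′-aryl]-2-(4-methoxyphenyl)-2,3-dihydro-1-benzofuran (trans ring 1) | COc1ccc([C@H]2Oc3ccc(Br)cc3[C@@H]2c2cc(OC)cc3c2[C@H](c2cc(OC)cc(OC)c2)[C@@H](c2ccc(OC)cc2)O3)cc1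
F9 | step 7 | 2-{2-bromo-4-methoxy-6-[(4-methoxybenzyl)oxy]phenyl}-2-(3,5-dimethoxyphenyl)oxirane (racemic) | COc1ccc(COc2cc(OC)cc(Br)c2C2(c3cc(OC)cc(OC)c3)CO2)cc1
F10 | step 7 | 2-{2-bromo-4-methoxy-6-[(4-methoxybenzyl)oxy]phenyl}-2-(3,5-dimethoxyphenyl)acetaldehyde (racemic) | COc1ccc(COc2cc(OC)cc(Br)c2C(C=O)c2cc(OC)cc(OC)c2)cc1
F11 | step 7 | 2-{2-bromo-4-methoxy-6-[(4-methoxybenzyl)oxy]phenyl}-2-(3,5-dimethoxyphenyl)-1-(4-methoxyphenyl)ethanol (diastereomer mixture) | COc1ccc(COc2cc(OC)cc(Br)c2C(c2cc(OC)cc(OC)c2)C(O)c2ccc(OC)cc2)cc1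
F12 | step 7 | racemic trans-4-bromo-3-(3,5-dimethoxyphenyl)-6-methoxy-2-(4-methoxyphenyl)-2,3-dihydro-1-benzofuran | Brc1cc(OC)cc2c1[C@H](c1cc(OC)cc(OC)c1)[C@@H](c1ccc(OC)cc1)O2.Brc1cc(OC)cc2c1[C@@H](c1cc(OC)cc(OC)c1)[C@H](c1ccc(OC)cc1)O2
F13 | step 18 | pentaphenol corresponding to nitrile 26 | Oc1ccc([C@H]2Oc3ccc(C#N)cc3[C@@H]2c2cc(O)cc3c2[C@H](c2cc(O)cc(O)c2)[C@@H](c2ccc(O)cc2)O3)cc1
F14 | step 18 | penta(tert-butyldimethylsilyl) ether of F13 | CC(C)(C)[Si](C)(C)Oc1ccc([C@H]2Oc3ccc(C#N)cc3[C@@H]2c2cc(O[Si](C)(C)C(C)(C)C)cc3c2[C@H](c2cc(O[Si](C)(C)C(C)(C)C)cc(O[Si](C)(C)C(C)(C)C)c2)[C@@H](c2ccc(O[Si](C)(C)C(C)(C)C)cc2)O3)cc1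
F15 | step 18 | penta-silylated 5-carbaldehyde from F14 | CC(C)(C)[Si](C)(C)Oc1ccc([C@H]2Oc3ccc(C=O)cc3[C@@H]2c2cc(O[Si](C)(C)C(C)(C)C)cc3c2[C@H](c2cc(O[Si](C)(C)C(C)(C)C)cc(O[Si](C)(C)C(C)(C)C)c2)[C@@H](c2ccc(O[Si](C)(C)C(C)(C)C)cc2)O3)cc1
F16 | step 18 | diethyl [3,5-bis(tert-butyldimethylsilyloxy)benzyl]phosphonate | CCOP(=O)(Cc1cc(O[Si](C)(C)C(C)(C)C)cc(O[Si](C)(C)C(C)(C)C)c1)OCC
F17 | step 18 | hepta(tert-butyldimethylsilyl) ether of trans-diptoindonesin B | CC(C)(C)[Si](C)(C)Oc1ccc([C@H]2Oc3ccc(/C=C/c4cc(O[Si](C)(C)C(C)(C)C)cc(O[Si](C)(C)C(C)(C)C)c4)cc3[C@@H]2c2cc(O[Si](C)(C)C(C)(C)C)cc3c2[C@H](c2cc(O[Si](C)(C)C(C)(C)C)cc(O[Si](C)(C)C(C)(C)C)c2)[C@@H](c2ccc(O[Si](C)(C)C(C)(C)C)cc2)O3)cc1
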